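**Assumption:** the SMILES is taken as drawn, i.e. the trans-fused (1S,3S,3aR,4R,5S,7aR)-hexahydroindenone acid; commercial 2-ethylhex-2-enal is used as its (E)-isomer.

## Retrosynthetic overview

1. Target 18 ⇐ keto aldehyde 17 ⇐ hydroxy aldehyde 16: only oxidation-state changes at the end (C2 carbinol → ketone, C4 CHO → CO2H).
2. 16 ⇐ linear tetraenal 15 by one intramolecular Diels–Alder reaction that closes the cyclohexene and the cyclopentane in the same step (bonds C4–C5 and C3a–C7a); C1 and C3 relay their configuration to C3a, C4, C5 and C7a.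
3. 15 ⇐ trienal 11 + silyl dienol ether 13 of 2-ethylhex-2-enal by an organocatalytic vinylogous Mukaiyama aldol addition (C2–C3 bond, two stereocentres).
4. 11 ⇐ (2R)-3-hydroxy-2-methylpropanal 6 by three E-selective olefinations (two formyl-ylide Wittig reactions, one benzyl Horner–Wadsworth–Emmons) and one oxidation.
5. 6 ⇐ propanal + formaldehyde: enamine-catalysed α-hydroxymethylation sets the first stereocentre.

## Route

Step 1
Reactants: 1 propyltriphenylphosphonium bromide; 2 ethyl formate
Product: 3 2-(triphenylphosphoranylidene)butanal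
Conditions: KOt-Bu (1.1 equiv), THF, 0 °C; then 2, 0 °C → rt
Reagents that add atoms: none
Why: C-formylation of the in situ ylide by ethyl formate (ylide acylation) followed by deprotonation of the acylphosphonium by the released alkoxide gives the formyl-stabilised ylide; no stereocentre is formed.

Step 2
Reactants: 4 propanal; 5 formaldehyde (37% aqueous); 3 2-(triphenylphosphoranylidene)butanal
Product: 7 (2E,4S)-2-ethyl-5-hydroxy-4-methylpent-2-enal, via (2R)-3-hydroxy-2-methylpropanal 6 (not isolated)
Conditions: 4 (1.5 equiv), 5 (1.0 equiv), (S)-α,α-diphenylprolinol trimethylsilyl ether (10 mol%), pH 7 buffer (NaH2PO4/Na2HPO4), toluene, 0 °C → rt; excess 4 evaporated; then 3 (2 equiv), 40 °C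
Reagents that add atoms: none
Why: Enamine-catalysed asymmetric α-hydroxymethylation (cross-aldol with formaldehyde), in which the bulky diarylsilyloxymethyl group of the (S)-catalyst blocks one face of the (E)-enamine so that formaldehyde adds to the Si face and gives (2R)-6 (the future C1 methyl stereocentre), which is trapped at once by an E-selective Wittig olefination with the stabilised ylide before it can racemise or dehydrate.

Step 3
Reactants: 7 (2E,4S)-2-ethyl-5-hydroxy-4-methylpent-2-enal; 3 2-(triphenylphosphoranylidene)butanal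
Product: 8 (2E,4E,6S)-2,4-diethyl-7-hydroxy-6-methylhepta-2,4-dienal
Conditions: 3 (1.5 equiv), toluene, 100 °C
Reagents that add atoms: none
Why: Second Wittig olefination with the same formyl-stabilised ylide, E-selective for the trisubstituted alkene; the ylide is too weakly basic to touch the γ-stereocentre and the free hydroxyl is inert.

Step 4
Reactants: 8 (2E,4E,6S)-2,4-diethyl-7-hydroxy-6-methylhepta-2,4-dienal; 9 diethyl benzylphosphonate
Product: 10 (2S,3E,5E,7E)-4,6-diethyl-2-methyl-8-phenylocta-3,5,7-trien-1-ol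
Conditions: 9 (2.3 equiv) + KOt-Bu (2.2 equiv), THF, 0 °C; then 8, −40 °C → rt
Reagents that add atoms: none
Why: Horner–Wadsworth–Emmons olefination with the preformed benzylphosphonate anion gives the (E)-styryl terminus, carbonyl addition being much faster than deprotonation of the remote allylic C–H, so the stereocentre is kept.

Step 5
Reactants: 10 (2S,3E,5E,7E)-4,6-diethyl-2-methyl-8-phenylocta-3,5,7-trien-1-ol
Product: 11 (2S,3E,5E,7E)-4,6-diethyl-2-methyl-8-phenylocta-3,5,7-trienal
Conditions: Dess–Martin periodinane (1.2 equiv), NaHCO3, CH2Cl2, 0 °C; filtered cold, used crude at once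
Reagents that add atoms: none
Why: Dess–Martin oxidation under buffered, amine-free conditions is the standard way to reach α-stereogenic β,γ-unsaturated aldehydes without epimerisation or conjugation, provided the aldehyde is not chromatographed and is used immediately.

Step 6
Reactants: 12 (2E)-2-ethylhex-2-enal
Product: 13 triethyl{[(1E,3E)-2-ethylhexa-1,3-dien-1-yl]oxy}silane
Conditions: Et3SiOTf (1.2 equiv), Et3N (1.5 equiv), Et2O, 0 °C → rt
Reagents that add atoms: triethylsilyl trifluoromethanesulfonate, CC[Si](CC)(CC)OS(=O)(=O)C(F)(F)F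
Why: Soft enolisation (O-silylation, then γ-deprotonation by the amine) gives the aldehyde-derived silyl dienol ether; the C1=C2 geometry (drawn E) is lost again in the next step, so an isomer mixture is acceptable.

Step 7
Reactants: 11 (2S,3E,5E,7E)-4,6-diethyl-2-methyl-8-phenylocta-3,5,7-trienal; 13 triethyl{[(1E,3E)-2-ethylhexa-1,3-dien-1-yl]oxy}silane
Product: 15 (2E,4S,5R,6S,7E,9E,11E)-2,4,8,10-tetraethyl-5-hydroxy-6-methyl-12-phenyldodeca-2,7,9,11-tetraenal, via 5-O-triethylsilyl ether 14 (not isolated)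
Conditions: confined BINOL-derived imidodiphosphorimidate (IDPi, N-triflyl core; 2 mol%), 13 (1.5 equiv), toluene, −78 °C; then HF·pyridine, THF, 0 °C
Reagents that add atoms: none
Why: Proposed new method: a metal-free, IDPi-catalysed vinylogous Mukaiyama aldol addition of an aldehyde-derived α,γ-dialkyl silyl dienol ether, in which 13 silylates the chiral acid to a silylium–IDPi ion pair that activates 11 as an O-silyl oxocarbenium ion inside the chiral anion pocket; attack comes from the γ-carbon of 13 (the α-carbon is ethyl-blocked and would give a quaternary centre), an open antiperiplanar transition state gives the 4,5-anti relationship, the catalyst enantiomer that attacks the aldehyde Si face is matched with Felkin–Anh control by the C6 stereocentre (5,6-syn), and silyl transfer to the aldolate releases the catalyst and a hindered δ-silyloxy α-branched enal that is not activated again. The closest known reaction types are IDPi-catalysed Mukaiyama aldol additions of simple aldehyde enol silanes and vinylogous Mukaiyama aldol additions of ester-derived silyl dienolates under disulfonimide or borane Lewis acid catalysis.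

Step 8
Reactants: 15 (2E,4S,5R,6S,7E,9E,11E)-2,4,8,10-tetraethyl-5-hydroxy-6-methyl-12-phenyldodeca-2,7,9,11-tetraenal
Product: 16 (1S,2R,3S,3aR,4R,5S,7aR)-3,4,5,7-tetraethyl-2-hydroxy-1-methyl-5-[(E)-2-phenylethenyl]-2,3,3a,4,5,7a-hexahydro-1H-indene-4-carbaldehyde
Conditions: toluene (5 mM), BHT (cat.), 100 °C
Reagents that add atoms: none
Why: Thermal intramolecular Diels–Alder reaction of the (E,E)-diene with the (E)-enal through the endo, trans-fused transition state; allylic 1,3-strain holds the C6–H and C4–H bonds of 15 in the planes of the diene and the dienophile, so the methyl- and ethyl-bearing centres together fix both π-faces and set C3a, C4, C5 and C7a (two adjacent quaternary centres) in one step.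

Step 9
Reactants: 16 (1S,2R,3S,3aR,4R,5S,7aR)-3,4,5,7-tetraethyl-2-hydroxy-1-methyl-5-[(E)-2-phenylethenyl]-2,3,3a,4,5,7a-hexahydro-1H-indene-4-carbaldehyde
Product: 17 (1S,3S,3aR,4R,5S,7aR)-3,4,5,7-tetraethyl-1-methyl-2-oxo-5-[(E)-2-phenylethenyl]-2,3,3a,4,5,7a-hexahydro-1H-indene-4-carbaldehyde
Conditions: Dess–Martin periodinane (1.5 equiv), NaHCO3, CH2Cl2, rt
Reagents that add atoms: none
Why: Dess–Martin oxidation of the secondary alcohol leaves the non-enolisable neopentyl aldehyde untouched; the two α-centres of the new cyclopentanone already have the all-trans, thermodynamically preferred arrangement, so they cannot be degraded by enolisation.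

Step 10
Reactants: 17 (1S,3S,3aR,4R,5S,7aR)-3,4,5,7-tetraethyl-1-methyl-2-oxo-5-[(E)-2-phenylethenyl]-2,3,3a,4,5,7a-hexahydro-1H-indene-4-carbaldehyde
Product: 18 (1S,3S,3aR,4R,5S,7aR)-3,4,5,7-tetraethyl-1-methyl-2-oxo-5-[(E)-2-phenylethenyl]-2,3,3a,4,5,7a-hexahydro-1H-indene-4-carboxylic acid
Conditions: NaClO2, NaH2PO4, 2-methyl-2-butene, t-BuOH/H2O, 0 °C → rt
Reagents that add atoms: sodium chlorite (NaClO2), [Na+].[O-]Cl=O
Why: Pinnick oxidation converts even hindered quaternary aldehydes into acids under mildly acidic buffered conditions, with 2-methyl-2-butene scavenging HOCl so that the styryl and trisubstituted alkenes survive; this avoids hydrolysing a hindered ester.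

## Compound list

1 | propyltriphenylphosphonium bromide | CCC[P+](c1ccccc1)(c1ccccc1)c1ccccc1.[Br-] | starting material
2 | ethyl formate | CCOC=O | starting material
3 | 2-(triphenylphosphoranylidene)butanal | CCC(C=O)=P(c1ccccc1)(c1ccccc1)c1ccccc1 | intermediate
4 | propanal | CCC=O | starting material
5 | formaldehyde (37% aqueous) | C=O | starting material
6 | (2R)-3-hydroxy-2-methylpropanal | O=C[C@H](C)CO | intermediate
7 | (2E,4S)-2-ethyl-5-hydroxy-4-methylpent-2-enal | O=C/C(CC)=C/[C@H](C)CO | intermediate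
8 | (2E,4E,6S)-2,4-diethyl-7-hydroxy-6-methylhepta-2,4-dienal | O=C/C(CC)=C/C(CC)=C/[C@H](C)CO | intermediate
9 | diethyl benzylphosphonate | CCOP(=O)(Cc1ccccc1)OCC | starting material
10 | (2S,3E,5E,7E)-4,6-diethyl-2-methyl-8-phenylocta-3,5,7-trien-1-ol | c1ccccc1/C=C/C(CC)=C/C(CC)=C/[C@H](C)CO | intermediate
11 | (2S,3E,5E,7E)-4,6-diethyl-2-methyl-8-phenylocta-3,5,7-trienal | c1ccccc1/C=C/C(CC)=C/C(CC)=C/[C@H](C)C=O | intermediate
12 | (2E)-2-ethylhex-2-enal | CCC/C=C(/C=O)CC | starting material
13 | triethyl{[(1E,3E)-2-ethylhexa-1,3-dien-1-yl]oxy}silane | CC/C=C/C(CC)=C/O[Si](CC)(CC)CC | intermediate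
14 | (2E,4S,5R,6S,7E,9E,11E)-2,4,8,10-tetraethyl-6-methyl-12-phenyl-5-(triethylsilyloxy)dodeca-2,7,9,11-tetraenal | c1ccccc1/C=C/C(CC)=C/C(CC)=C/[C@H](C)[C@@H](O[Si](CC)(CC)CC)[C@@H](CC)/C=C(CC)/C=O | intermediate
15 | (2E,4S,5R,6S,7E,9E,11E)-2,4,8,10-tetraethyl-5-hydroxy-6-methyl-12-phenyldodeca-2,7,9,11-tetraenal | c1ccccc1/C=C/C(CC)=C/C(CC)=C/[C@H](C)[C@@H](O)[C@@H](CC)/C=C(CC)/C=O | intermediate
16 | (1S,2R,3S,3aR,4R,5S,7aR)-3,4,5,7-tetraethyl-2-hydroxy-1-methyl-5-[(E)-2-phenylethenyl]-2,3,3a,4,5,7a-hexahydro-1H-indene-4-carbaldehyde | CCC1=C[C@@](/C=C/c2ccccc2)(CC)[C@](CC)(C=O)[C@@H]2[C@@H]1[C@H](C)[C@@H](O)[C@H]2CC | intermediate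
17 | (1S,3S,3aR,4R,5S,7aR)-3,4,5,7-tetraethyl-1-methyl-2-oxo-5-[(E)-2-phenylethenyl]-2,3,3a,4,5,7a-hexahydro-1H-indene-4-carbaldehyde | CCC1=C[C@@](/C=C/c2ccccc2)(CC)[C@](CC)(C=O)[C@@H]2[C@@H]1[C@H](C)C(=O)[C@H]2CC | intermediate
18 | (1S,3S,3aR,4R,5S,7aR)-3,4,5,7-tetraethyl-1-methyl-2-oxo-5-[(E)-2-phenylethenyl]-2,3,3a,4,5,7a-hexahydro-1H-indene-4-carboxylic acid | CCC1=C[C@@](/C=C/c2ccccc2)(CC)[C@](CC)(C(=O)O)[C@@H]2[C@@H]1[C@H](C)C(=O)[C@H]2CC | target

## Step count and risk

Total steps: 10. Longest linear sequence: 9 steps (1, 2, 3, 4, 5, 7, 8, 9, 10); it is 8 steps from propanal, and step 6 is a one-step side branch.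

The three steps most likely to fail:

**Step 7 (the proposed new aldol).** The IDPi system may give poor γ-selectivity or poor turnover with this hindered dienol ether, or the strongly acidic ion pair may enolise 11. The fallback sets out from 11 and comes back at 15, using only known, substrate-controlled chemistry. Commercial (2E)-2-ethylhex-2-enoic acid is esterified (MeI, K2CO3, DMF) to methyl (2E)-2-ethylhex-2-enoate F3. This is converted (LiN(i-Pr)2, DMPU, t-BuMe2SiCl, THF, −78 °C) into the silyl ketene acetal tert-butyl{[(1Z,3E)-2-ethyl-1-methoxyhexa-1,3-dien-1-yl]oxy}dimethylsilane F4. A vinylogous Mukaiyama aldol addition of F4 to 11 with B(C6F5)3 (10 mol%) and i-PrOH in Et2O at −78 °C (γ-attack, anti, Felkin–Anh) gives methyl (2E,4S,5R,6S,7E,9E,11E)-2,4,8,10-tetraethyl-5-hydroxy-6-methyl-12-phenyldodeca-2,7,9,11-tetraenoate F5. Reduction with i-Bu2AlH (CH2Cl2, −78 °C) gives (2E,4S,5R,6S,7E,9E,11E)-2,4,8,10-tetraethyl-6-methyl-12-phenyldodeca-2,7,9,11-tetraene-1,5-diol F6. MnO2 (CH2Cl2, rt) then oxidises only the allylic primary alcohol and returns 15.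

**Step 2 (one-pot hydroxymethylation and Wittig).** The formyl ylide 3 may react too slowly with the hydrated or dimeric form of 6, and warming would cost enantiomeric purity or cause dehydration. The fallback sets out from 6 (generated in the same way) and comes back at 7. Aldehyde 6 is trapped at room temperature with commercial ethyl 2-(triphenylphosphoranylidene)butanoate, a much more reactive ester-stabilised ylide, to give ethyl (2E,4S)-2-ethyl-5-hydroxy-4-methylpent-2-enoate F1. Reduction with i-Bu2AlH (CH2Cl2, −78 °C) gives (2E,4S)-2-ethyl-4-methylpent-2-ene-1,5-diol F2, and MnO2 oxidises the allylic hydroxyl alone to return 7.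

**Step 8 (intramolecular Diels–Alder).** Heating may be slow because two adjacent quaternary centres are formed, and the free hydroxyl may lower the trans/cis ratio. The fallback sets out from 14 (isolated instead of being desilylated in step 7) and comes back at 16. Me2AlCl (1.1 equiv, CH2Cl2, −78 → −20 °C) promotes the cycloaddition of the silyl-protected enal at low temperature, where the endo, trans-fused pathway is favoured most strongly, and gives (1S,2R,3S,3aR,4R,5S,7aR)-3,4,5,7-tetraethyl-1-methyl-5-[(E)-2-phenylethenyl]-2-(triethylsilyloxy)-2,3,3a,4,5,7a-hexahydro-1H-indene-4-carbaldehyde F7. HF·pyridine (THF, 0 °C) then returns 16.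

## Further compounds

F1 | step 2 | ethyl (2E,4S)-2-ethyl-5-hydroxy-4-methylpent-2-enoate | CCOC(=O)/C(CC)=C/[C@H](C)CO
F2 | step 2 | (2E,4S)-2-ethyl-4-methylpent-2-ene-1,5-diol | OC/C(CC)=C/[C@H](C)CO
F3 | step 7 | methyl (2E)-2-ethylhex-2-enoate | CCC/C=C(\CC)C(=O)OC
F4 | step 7 | tert-butyl{[(1Z,3E)-2-ethyl-1-methoxyhexa-1,3-dien-1-yl]oxy}dimethylsilane | CC/C=C/C(CC)=C(/OC)O[Si](C)(C)C(C)(C)C
F5 | step 7 | methyl (2E,4S,5R,6S,7E,9E,11E)-2,4,8,10-tetraethyl-5-hydroxy-6-methyl-12-phenyldodeca-2,7,9,11-tetraenoate | c1ccccc1/C=C/C(CC)=C/C(CC)=C/[C@H](C)[C@@H](O)[C@@H](CC)/C=C(CC)/C(=O)OC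
F6 | step 7 | (2E,4S,5R,6S,7E,9E,11E)-2,4,8,10-tetraethyl-6-methyl-12-phenyldodeca-2,7,9,11-tetraene-1,5-diol | c1ccccc1/C=C/C(CC)=C/C(CC)=C/[C@H](C)[C@@H](O)[C@@H](CC)/C=C(CC)/CO
F7 | step 8 | (1S,2R,3S,3aR,4R,5S,7aR)-3,4,5,7-tetraethyl-1-methyl-5-[(E)-2-phenylethenyl]-2-(triethylsilyloxy)-2,3,3a,4,5,7a-hexahydro-1H-indene-4-carbaldehyde | CCC1=C[C@@](/C=C/c2ccccc2)(CC)[C@](CC)(C=O)[C@@H]2[C@@H]1[C@H](C)[C@@H](O[Si](CC)(CC)CC)[C@H]2CC
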